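The grey run is the place to start on these four flasks. At 8.00 h it holds 21% target with 31% starting material left, so the share of consumed starting material that has become target, the selectivity to target, is 30.4%. The blue run, with 2 equiv of second substrate, gives 30.6% at 10.0 h, level with grey within the scatter. Grey at 12.0 h, with starting material down to 20%, still reads 30.0%.

| flask | starting material | second substrate | free catalyst | remark | time |
|---|---|---|---|---|---|
| grey | 10 mM | 1 equiv | 10 mol% | run made earlier |  |
| blue | 10 mM | 2 equiv | 10 mol% | run made earlier |  |
| east | 10 mM (fed, over 40 h) | 1.00 equiv | 10 mol% | all else is in the flask from the start; the feed brings no volume worth counting | 2.5 d |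
| west | 10 mM | 1.00 equiv | 10 mol% | everything together at the start | 2.5 d |
| south | 10 mM | 1.00 equiv (fed, over 40 h) | 10 mol% | all else is in the flask from the start; the feed brings no volume worth counting | 2.5 d |
| north-west | 10 mM | 1.00 equiv (fed, over 10 h) | 10 mol% | all else is in the flask from the start; the feed brings no volume worth counting | 2.5 d |

| run | time / h | target / % | starting material / % |
|---|---|---|---|
| grey | 2.50 | 8 | 71 |
| grey | 8.00 | 21 | 31 |
| grey | 12.0 | 24 | 20 |
| grey | 20.0 | 35 | 4 |
| grey | 30.0 | 31 | 0 |
| grey | 40.0 | 29 | 0 |
| blue | 1.33 | 3 | 81 |
| blue | 4.00 | 9 | 59 |
| blue | 6.00 | 12 | 48 |
| blue | 10.0 | 22 | 28 |
| blue | 15.0 | 27 | 9 |
| blue | 20.0 | 29 | 4 |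

(standard deviation of a reading: 2 percentage points)

* the flask with the highest amount of target, in percent of the starting material charged ("all alike" if they lie within 1.5 percentage points) (east / west / south / north-west / all alike)
* final target, as a percentage of the starting material charged, in east
* final target, as a percentage of the starting material charged, in west
* final target, as a percentage of the starting material charged, in south
* final target, as a percentage of the starting material charged, in north-west



The hunch offered with the request for a quick number was that the order of addition hardly matters. That is the symmetric case, and it makes a good zero for the scale: a feed that leaves this share alone puts the same target in each flask once the starting material is consumed. The reckoning here therefore commits to all four flasks alike, near 30.4%, a share taken from one early pair of readings and carrying their scatter; what a feed has changed is then to be read by holding its flask against west, which has no feed.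

The forecast differs. It names east as highest, with 29.5% there, and gives 27% for west, 27% for south and 27% for north-west, all below the zero. On feeding it says “slow feeding gains little from selectivity”.

The flasks give 46.5% in east, 28.5% in west, 31.6% in south and 29.6% in north-west. East is highest, as the forecast named it, but stands 17 percentage points above its number.

    starting material + free catalyst ⇌ catalyst intermediate A (K = 910 /M, k = 2300 /M/h)
    catalyst intermediate A ⇌ free catalyst + target (K = 0.360 M, k = 0.450 /h)
    second substrate + free catalyst ⇌ catalyst intermediate B (K = 28000 /M, k = 190 /M/h)
    catalyst intermediate B → free catalyst + second product (k = 1.10 /h)
    target ⇌ isomer of the product (K = 0.760, k = 0.0170 /h)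
    starting material → uncatalysed product (k = 0.0820 /h)

On the carried share, east reaches 46.6%, above the zero of 30.4%. At 0.392 d in east, the forward step of starting material onto free catalyst uses starting material 11 times as fast as its passage to uncatalysed product. The same flask as east with 2.5 mol% of free catalyst lies on the other side of the zero, at a share of 16.5%, with 74.9% standing as uncatalysed product.

The data were generated by integration with constants of no real substance, noise included.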